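Per molar of capture agent is how I counted the trapped intermediate. The step thought to make it joins one complex with one exchanged to one capture agent, so I took its rate as proportional to both concentrations and followed the complex with one exchanged, the branch point.

| flask | starting complex | incoming ligand | capture agent | temperature | remark | time |
|---|---|---|---|---|---|---|
| blue | 0.050 M | 0.15 M | 0.015 M | 45 °C | run made earlier |  |
| grey | 0.050 M | 0.075 M | 0.015 M | 56 °C | run made earlier |  |
| green | 0.050 M | 0.11 M | 0.015 M | 45 °C | run made earlier |  |
| violet | 0.10 M | 0.15 M | 0.015 M | 56 °C | run made earlier |  |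
| ash | 0.050 M (fed, over 5.0 h) | 0.150 M | 0.0150 M | 50 °C | all else is in the flask from the start; the feed brings no volume worth counting | 12 h |
| birch | 0.050 M (in portions, 5, over 5.0 h) | 0.150 M | 0.0150 M | 50 °C | first portion at the start, last at 5.0 h | 12 h |
| alder | 0.050 M (fed, over 5.0 h) | 0.150 M | 0.0150 M |  | the addition at 20 °C, then warmed to 50 °C; the feed brings no volume worth counting | 12 h |
| oak | 0.050 M | 0.150 M | 0.0150 M | 50 °C | everything together at the start | 12 h |

| run | time / h | complex with two exchanged / % | trapped intermediate / % |
|---|---|---|---|
| blue | 0.500 | 2 | 0 |
| blue | 1.00 | 1 | 2 |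
| blue | 1.50 | 7 | 0 |
| blue | 2.50 | 12 | 0 |
| blue | 4.00 | 14 | 1 |
| blue | 8.00 | 21 | 4 |
| grey | 1.33 | 10 | 0 |
| grey | 2.50 | 6 | 1 |
| grey | 4.00 | 9 | 3 |
| grey | 5.00 | 10 | 5 |
| grey | 6.00 | 9 | 7 |
| grey | 8.00 | 10 | 10 |
| green | 0.500 | 0 | 0 |
| green | 1.00 | 2 | 1 |
| green | 1.50 | 1 | 2 |
| green | 2.50 | 11 | 1 |
| green | 4.00 | 11 | 0 |
| green | 8.00 | 16 | 4 |
| violet | 1.33 | 10 | 1 |
| violet | 3.00 | 10 | 4 |
| violet | 4.00 | 14 | 8 |
| violet | 6.00 | 11 | 9 |
| violet | 8.00 | 8 | 9 |

(each reading ± 2 percentage points)

* the flask with the highest share of complex with two exchanged in complex with two exchanged plus trapped intermediate ("all alike" if they lie within 1.5 percentage points) (ash / birch / alder / oak / all alike)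
* share of complex with two exchanged in complex with two exchanged plus trapped intermediate at the end, ash
* share of complex with two exchanged in complex with two exchanged plus trapped intermediate at the end, birch
* share of complex with two exchanged in complex with two exchanged plus trapped intermediate at the end, alder
* share of complex with two exchanged in complex with two exchanged plus trapped intermediate at the end, oak

- the numbers in the tables scatter by 2 percentage points (one standard deviation)
- steps thought possible: starting complex + incoming ligand -> leaving ligand + complex with one exchanged; complex with one exchanged + incoming ligand <-> leaving ligand + complex with two exchanged; complex with one exchanged + capture agent -> trapped intermediate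

In the first instants the starting complex meets incoming ligand, in oak 0.150 M against 0.050 M, and I treated that exchange as pseudo-first-order. Grey read 0% of trapped intermediate at 1.33 h. In the middle the complex with one exchanged should climb roughly with the clock, so trapping should go with the square of warm time. Grey read 3% at 4.00 h and 10% at 8.00 h, a factor of 3.33 where the square gives 4.00. Over those hours grey's complex with two exchanged read 9% and then 10%, so late hours lower the share.

For the end I needed trapping near 50 °C, which lies close to the middle of 45 °C and 56 °C. At 8.00 h blue read 4% and grey 10%. Grey also held less incoming ligand than blue, and I made no correction for that difference. Their geometric mean, divided by the capture charge, gave my trapping yield, the fraction of the charged starting complex trapped in 8.00 h of warm time per molar of capture agent: 4.22 M⁻¹.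

Oak has 12 h of warm time, so I reckoned 14.2% trapped. Ash and birch hold their complex 9.50 h on average, which gave 8.92%. Alder's addition stands colder than any run, so I counted 7.00 h for it and got 4.84%. Holding the complex with two exchanged at blue's 21%, my shares were 59.7% for oak, 70.2% for ash and birch, and 81.3% for alder.

The forecast, holding that “the second exchange is reversible”, named alder and gave 72% for ash, 71% for birch, 81% for alder and 63% for oak, which at oak lies 3.4 percentage points above mine.

    starting complex + incoming ligand → leaving ligand + complex with one exchanged (k = 4.01 × 10⁻⁴ M⁻¹ s⁻¹, Ea = 68.0 kJ mol⁻¹)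
    complex with one exchanged + incoming ligand ⇌ leaving ligand + complex with two exchanged (K = 0.220, k = 0.00190 M⁻¹ s⁻¹, Ea = 71.0 kJ mol⁻¹, ΔH = −14.0 kJ mol⁻¹)
    complex with one exchanged + capture agent → trapped intermediate (k = 7.37 × 10⁻⁴ M⁻¹ s⁻¹, Ea = 87.0 kJ mol⁻¹)
    (constants at 50 °C)

The flask with the highest share was alder: ash 68.8%, birch 68.9%, alder 76.2%, oak 61.9%. Alder held 6.66% of trapped intermediate at 12.0 h, more than my reckoning. Earlier, at the change of temperature at 5.00 h, alder already held 3.50% of complex with one exchanged. Through the yield, that amount corresponds to 8.21 h of warm time in alder. The same yield over the same time, for the neighbour of alder charged with 0.0060 M of capture agent, gives 2.67%, and that flask held 2.76%.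

All runs were generated by integration for substances that don't exist; noise was put on by code.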